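The feature exploited is the (E)-trisubstituted C13(C16)=C14 olefin whose C15 methylene hangs on the tertiary C4′ oxygen of eudesmane ring A: the target is cut at C13–C16 and C14–C15. A terminal C13≡C14 alkyne on the labdane decalin undergoes syn methyl-metalation, and the resulting C14–aluminium bond is alkylated by a chloromethyl ether already carrying the C4′ oxygen. One operation thus installs the C16 methyl, the C15 methylene and the olefin geometry, and the congested C4′–O bond never has to be made. The precursors are a 15,16-dinorlabd-8(17)-en-13-yne C19 ester, cut down from trans-communic acid, and the 11′-O-silyl 4′-O-chloromethyl ether of cryptomeridiol, made from β-eudesmol; both silicon groups later fall to fluoride.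

Key step: step 10

Assumption: (+)-trans-communic acid and (+)-β-eudesmol are bought as catalogue natural products of the configurations drawn; labdane atoms carry plain numbers, eudesmane atoms primed numbers, and the alkyne partner, which keeps C14 and lacks only C15 and C16, is named as a 15,16-dinorlabdane.

Step 1
Reactants: 1 (+)-trans-communic acid
Product: 2 2-(trimethylsilyl)ethyl trans-communate
Conditions: Me3SiCH2CH2OH, PPh3, DIAD (added last), THF, 0 °C → rt
Reagents that add atoms: 2-(trimethylsilyl)ethanol, C[Si](C)(C)CCO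
Why: Mitsunobu esterification, in which the carboxylate is the nucleophile and displaces the phosphonium-activated primary alcohol, so the shielded axial C19 carbonyl is never attacked, DIAD is consumed by PPh3 before it can meet the diene, and no stereocentre is touched.

Step 2
Reactants: 2 2-(trimethylsilyl)ethyl trans-communate
Product: 4 2-(trimethylsilyl)ethyl 12-hydroxy-13,14,15,16-tetranorlabd-8(17)-en-19-oate, via C12 aldehyde 3 (not isolated)
Conditions: O3 (1.0 equiv, standardised CH2Cl2 solution), CH2Cl2–MeOH, −78 °C; then NaBH4, −78 → 0 °C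
Reagents that add atoms: ozone, [O-][O+]=O
Why: Ozonolysis with reductive borohydride work-up, in which one equivalent of ozone should cleave the electron-rich trisubstituted C12=C13 bond of the diene ahead of the monosubstituted C14=C15 and the more hindered 1,1-disubstituted C8=C17 bonds, and hydride then reduces the C12 aldehyde in the same flask without touching the hindered ester.

Step 3
Reactants: 4 2-(trimethylsilyl)ethyl 12-hydroxy-13,14,15,16-tetranorlabd-8(17)-en-19-oate
Product: 5 2-(trimethylsilyl)ethyl 12-iodo-13,14,15,16-tetranorlabd-8(17)-en-19-oate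
Conditions: I2, PPh3, imidazole, CH2Cl2, 0 °C → rt
Reagents that add atoms: iodine, II
Why: Appel-type iodination, in which iodide displaces the alkoxyphosphonium group at the unhindered primary C12 while imidazole keeps the medium non-acidic, so the exocyclic olefin does not cyclise onto or migrate toward the side chain.

Step 4
Reactants: 5 2-(trimethylsilyl)ethyl 12-iodo-13,14,15,16-tetranorlabd-8(17)-en-19-oate
Product: 6 2-(trimethylsilyl)ethyl 15,16-dinorlabd-8(17)-en-13-yn-19-oate
Conditions: HC≡CLi·H2NCH2CH2NH2, DMSO, 15 °C → rt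
Reagents that add atoms: lithium acetylide–ethylenediamine complex, [Li+].[C-]#C.NCCN
Why: SN2 alkylation of lithium acetylide by the unbranched primary iodide in a dipolar aprotic solvent forms C12–C13, while the neopentyl-type C19 ester is too shielded to be attacked.

Step 5
Reactants: 7 (+)-β-eudesmol
Product: 8 11-(triethylsilyloxy)eudesm-4(15)-ene
Conditions: Et3SiOTf, 2,6-lutidine, CH2Cl2, −78 → 0 °C
Reagents that add atoms: triethylsilyl trifluoromethanesulfonate, CC[Si](CC)(CC)OS(=O)(=O)C(F)(F)F
Why: Silyl triflate silylation is needed for the hindered tertiary C11′ hydroxyl, and the lutidine buffer keeps the exocyclic C4′=C15′ olefin from migrating.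

Step 6
Reactants: 8 11-(triethylsilyloxy)eudesm-4(15)-ene
Product: 9 4α,15-epoxy-11-(triethylsilyloxy)eudesmane
Conditions: mCPBA, NaHCO3, CH2Cl2, 0 °C
Reagents that add atoms: 3-chloroperbenzoic acid, OOC(=O)c1cccc(Cl)c1
Why: Prilezhaev epoxidation, in which the peracid should approach C4′=C15′ from the α-face because the axial C10′ methyl group blocks the β-face, so the new C4′ stereocentre carries its oxygen α (equatorial) as the target requires.

Step 7
Reactants: 9 4α,15-epoxy-11-(triethylsilyloxy)eudesmane
Product: 10 11-(triethylsilyloxy)eudesman-4α-ol (cryptomeridiol 11-O-triethylsilyl ether)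
Conditions: LiEt3BH, THF, 0 °C → rt
Reagents that add atoms: none
Why: SN2 hydride opening of the epoxide at its unhindered CH2 terminus leaves the C4′–O bond, and hence the C4′ configuration set in step 6, untouched and turns C15′ into the β-methyl group.

Step 8
Reactants: 10 11-(triethylsilyloxy)eudesman-4α-ol
Product: 11 4α-[(methylthio)methoxy]-11-(triethylsilyloxy)eudesmane
Conditions: DMSO, Ac2O, AcOH, rt, 48 h
Reagents that add atoms: dimethyl sulfoxide, CS(C)=O
Why: Pummerer-type methylthiomethylation, in which the small methyl(methylene)sulfonium electrophile O-alkylates a tertiary alcohol that resists acetylation, without touching the C4′ stereocentre.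

Step 9
Reactants: 11 4α-[(methylthio)methoxy]-11-(triethylsilyloxy)eudesmane
Product: 12 4α-(chloromethoxy)-11-(triethylsilyloxy)eudesmane (cryptomeridiol 11-O-triethylsilyl 4-O-chloromethyl ether)
Conditions: SO2Cl2 (1.05 equiv), CH2Cl2, −78 → 0 °C; volatiles removed in vacuo (toluene chase), used crude
Reagents that add atoms: sulfuryl chloride, O=S(=O)(Cl)Cl
Why: Chlorinolysis of the O,S-acetal, in which sulfur is chlorinated and chloride displaces the sulfonium group at the acetal carbon, gives the α-chloro ether with only volatile co-products, and the tertiary silyl ether is inert because no protic acid is formed.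

Step 10
Reactants: 6 2-(trimethylsilyl)ethyl 15,16-dinorlabd-8(17)-en-13-yn-19-oate; 12 4α-(chloromethoxy)-11-(triethylsilyloxy)eudesmane; 13 trimethylaluminium
Product: 16 2-(trimethylsilyl)ethyl 15-[(11′-triethylsilyloxyeudesman-4′α-yl)oxy]labda-8(17),13E-dien-19-oate, via alkenyldimethylalane 14 (not isolated), via lithium alanate 15 (not isolated)
Conditions: Cp2ZrCl2 (0.3 equiv), 13 (3 equiv), (CH2Cl)2, rt; volatiles removed in vacuo, hexane extract; n-BuLi, hexane–THF, −78 → 0 °C; 12 (0.8 equiv), THF, −78 °C → rt; aq. NaHCO3
Reagents that add atoms: trimethylaluminium (13), C[Al](C)C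
Why: Zirconocene-catalysed methylalumination (Negishi carboalumination) adds CH3 and Al syn across C13≡C14 of 6 with the methyl on the internal carbon C13 (new C13–C16 bond), so that in alane 14 the aluminium on C14 is cis to C16 and trans to C12. Once excess Me3Al has been pumped off, n-BuLi turns 14 into the more nucleophilic, non-Lewis-acidic alanate 15, which hands over its alkenyl group, with retention at C14, to the primary, oxygen-activated CH2Cl carbon of 12 (new C14–C15 bond), while the C4′–O bond and its configuration come unchanged from 12. The closest known reaction type is the alkylation of (E)-2-methylalkenylalanates, made in the same way, with chloromethyl methyl ether to give (E)-allylic methyl ethers; here the methyl of that ether is replaced by a tertiary alkyl group remote from the reacting carbon. No ring is closed and no stereocentre is formed; the only stereochemical element created, the (E) geometry of C13=C14, is fixed by the syn carbometalation and by retention in the C–Al to C–C exchange. The step needs regioselectivity (methyl to C13), secured by the terminal alkyne, and chemoselectivity for the alkyne over the C8=C17 olefin and the C19 ester, secured because 1,1-disubstituted olefins do not carboaluminate under Cp2ZrCl2/Me3Al at room temperature and the neopentyl-type ester is too shielded to react with Me–Al or the briefly present butyllithium.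

Step 11
Reactants: 16 2-(trimethylsilyl)ethyl 15-[(11′-triethylsilyloxyeudesman-4′α-yl)oxy]labda-8(17),13E-dien-19-oate
Product: 17 15-[(11′-hydroxyeudesman-4′α-yl)oxy]labda-8(17),13E-dien-19-oic acid (target)
Conditions: TBAF (5 equiv), THF, rt → 45 °C; then dilute aq. HCl to pH 4, 0 °C
Reagents that add atoms: none
Why: Fluoride-induced desilylation, in which attack at silicon fragments the 2-(trimethylsilyl)ethyl ester to carboxylate and ethylene regardless of the shielding of C19 and also cleaves the tertiary Si–O bond at C11′, while the allyl tert-alkyl ether and both olefins are inert to fluoride.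

Compound list
1 | (+)-trans-communic acid, labda-8(17),12E,14-trien-19-oic acid (4S,5R,9S,10R; 4α-Me, 4β-CO2H, 5α-H, 9α-H, 10β-Me) | C=C1CC[C@@H]2[C@](C)(CCC[C@]2(C)C(=O)O)[C@H]1C/C=C(\C)C=C | starting material
2 | 2-(trimethylsilyl)ethyl trans-communate (ring stereochemistry as 1) | C=C1CC[C@@H]2[C@](C)(CCC[C@]2(C)C(=O)OCC[Si](C)(C)C)[C@H]1C/C=C(\C)C=C | intermediate
3 | 2-(trimethylsilyl)ethyl 12-oxo-13,14,15,16-tetranorlabd-8(17)-en-19-oate (ring stereochemistry as 1; not isolated) | C=C1CC[C@@H]2[C@](C)(CCC[C@]2(C)C(=O)OCC[Si](C)(C)C)[C@H]1CC=O | intermediate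
4 | 2-(trimethylsilyl)ethyl 12-hydroxy-13,14,15,16-tetranorlabd-8(17)-en-19-oate (ring stereochemistry as 1) | C=C1CC[C@@H]2[C@](C)(CCC[C@]2(C)C(=O)OCC[Si](C)(C)C)[C@H]1CCO | intermediate
5 | 2-(trimethylsilyl)ethyl 12-iodo-13,14,15,16-tetranorlabd-8(17)-en-19-oate (ring stereochemistry as 1) | C=C1CC[C@@H]2[C@](C)(CCC[C@]2(C)C(=O)OCC[Si](C)(C)C)[C@H]1CCI | intermediate
6 | 2-(trimethylsilyl)ethyl 15,16-dinorlabd-8(17)-en-13-yn-19-oate (ring stereochemistry as 1) | C=C1CC[C@@H]2[C@](C)(CCC[C@]2(C)C(=O)OCC[Si](C)(C)C)[C@H]1CCC#C | intermediate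
7 | (+)-β-eudesmol, eudesm-4(15)-en-11-ol (5S,7R,10R; 5α-H, 7β-hydroxyisopropyl, 10β-Me) | C=C1CCC[C@]2(C)CC[C@@H](C(C)(C)O)C[C@H]21 | starting material
8 | 11-(triethylsilyloxy)eudesm-4(15)-ene (stereochemistry as 7) | C=C1CCC[C@]2(C)CC[C@@H](C(C)(C)O[Si](CC)(CC)CC)C[C@H]21 | intermediate
9 | 4α,15-epoxy-11-(triethylsilyloxy)eudesmane (4R,5R,7R,10R; epoxide oxygen α, CH2 β) | C1O[C@@]12CCC[C@]3(C)CC[C@@H](C(C)(C)O[Si](CC)(CC)CC)C[C@H]32 | intermediate
10 | 11-(triethylsilyloxy)eudesman-4α-ol, cryptomeridiol 11-O-triethylsilyl ether (4R,5R,7R,10R; 4α-OH, 4β-Me) | O[C@]1(C)CCC[C@]2(C)CC[C@@H](C(C)(C)O[Si](CC)(CC)CC)C[C@H]21 | intermediate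
11 | 4α-[(methylthio)methoxy]-11-(triethylsilyloxy)eudesmane (4R,5R,7R,10R) | CSCO[C@]1(C)CCC[C@]2(C)CC[C@@H](C(C)(C)O[Si](CC)(CC)CC)C[C@H]21 | intermediate
12 | 4α-(chloromethoxy)-11-(triethylsilyloxy)eudesmane (4R,5R,7R,10R) | ClCO[C@]1(C)CCC[C@]2(C)CC[C@@H](C(C)(C)O[Si](CC)(CC)CC)C[C@H]21 | intermediate
13 | trimethylaluminium | C[Al](C)C | starting material
14 | 2-(trimethylsilyl)ethyl 14-(dimethylalumanyl)-15-norlabda-8(17),13E-dien-19-oate (Al on C14 trans to C12; not isolated) | C=C1CC[C@@H]2[C@](C)(CCC[C@]2(C)C(=O)OCC[Si](C)(C)C)[C@H]1CC/C(C)=C/[Al](C)C | intermediate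
15 | lithium butyldimethylalanate derived from 14 (same 13E-alkenyl group on aluminium; not isolated) | C=C1CC[C@@H]2[C@](C)(CCC[C@]2(C)C(=O)OCC[Si](C)(C)C)[C@H]1CC/C(C)=C/[Al-](C)(C)CCCC.[Li+] | intermediate
16 | 2-(trimethylsilyl)ethyl 15-[(11′-triethylsilyloxyeudesman-4′α-yl)oxy]labda-8(17),13E-dien-19-oate (4S,5R,9S,10R; 4′R,5′R,7′R,10′R) | C=C1CC[C@@H]2[C@](C)(CCC[C@]2(C)C(=O)OCC[Si](C)(C)C)[C@H]1CC/C(C)=C/CO[C@]1(C)CCC[C@]2(C)CC[C@@H](C(C)(C)O[Si](CC)(CC)CC)C[C@H]21 | intermediate
17 | 15-[(11′-hydroxyeudesman-4′α-yl)oxy]labda-8(17),13E-dien-19-oic acid, CNP0156875.1 (4S,5R,9S,10R; 4′R,5′R,7′R,10′R) | C=C1CC[C@@H]2[C@](C)(CCC[C@]2(C)C(=O)O)[C@H]1CC/C(C)=C/CO[C@]1(C)CCC[C@]2(C)CC[C@@H](C(C)(C)O)C[C@H]21 | target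

Total step count: 11 (steps 1–4 labdane arm, steps 5–9 eudesmane arm, step 10 union, step 11 unmasking).
Longest linear sequence: 7 steps (7 → 17 through steps 5–11).

Steps most likely to fail

Step 10. Transfer of the alkenyl group from the alanate to the bulky tertiary-alkyl chloromethyl ether may be slower than protodealumination, or than ionisation of the α-chloro ether with loss of formaldehyde. The fallback sets out from 6, uses 10 and comes back at 16. The same methylalumination of 6 is run, but alanate 15 is quenched with paraformaldehyde to give 2-(trimethylsilyl)ethyl isocupressate F1. Appel bromination (CBr4, PPh3, CH2Cl2, 0 °C) should then give the (E)-allylic bromide 2-(trimethylsilyl)ethyl 15-bromolabda-8(17),13E-dien-19-oate F2. Williamson etherification of F2 with the potassium alkoxide of 10 (KH, 18-crown-6, THF, 0 °C → rt) should give 16. This makes the O–C15 bond with the hindered tertiary alkoxide as nucleophile, which is slower and more prone to elimination, but it is established chemistry.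

Step 2. Ozone may not discriminate cleanly: competing cleavage of the exocyclic C8=C17 bond, or first attack at the vinyl terminus, would erode the yield. The fallback sets out from 2 and comes back at 4. Exhaustive ozonolysis (excess O3, CH2Cl2–MeOH, −78 °C; Me2S) removes C13–C17 altogether and should give 2-(trimethylsilyl)ethyl 8,12-dioxo-13,14,15,16,17-pentanorlabdan-19-oate F3. The aldehyde alone is reduced (NaBH(OAc)3, or NaBH4 at −78 °C) to 2-(trimethylsilyl)ethyl 12-hydroxy-8-oxo-13,14,15,16,17-pentanorlabdan-19-oate F4, which stands in equilibrium with its 8,12-hemiketal. Wittig methylenation with excess Ph3P=CH2 (from Ph3PCH3Br and KOtBu, THF–toluene, 70 °C) rebuilds C8=C17 and should give 4. C9, α to the ketone, should keep its equatorial side chain, the thermodynamically preferred arrangement.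

Step 8. The Pummerer-type etherification of the hindered tertiary hydroxyl may stall, and long exposure to acetic acid may cost the triethylsilyl ether. The fallback sets out from 10 and comes back at 11. The alcohol is deprotonated (KH, THF–DME, 0 °C) and the alkoxide is alkylated with chloromethyl methyl sulfide in the presence of NaI, a base-mediated Williamson route to the same O,S-acetal 11 that involves no acid. No compound outside the list is formed (F0).

Further compounds
F1 | step 10 | 2-(trimethylsilyl)ethyl isocupressate, 2-(trimethylsilyl)ethyl 15-hydroxylabda-8(17),13E-dien-19-oate | C=C1CC[C@@H]2[C@](C)(CCC[C@]2(C)C(=O)OCC[Si](C)(C)C)[C@H]1CC/C(C)=C/CO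
F2 | step 10 | 2-(trimethylsilyl)ethyl 15-bromolabda-8(17),13E-dien-19-oate | C=C1CC[C@@H]2[C@](C)(CCC[C@]2(C)C(=O)OCC[Si](C)(C)C)[C@H]1CC/C(C)=C/CBr
F3 | step 2 | 2-(trimethylsilyl)ethyl 8,12-dioxo-13,14,15,16,17-pentanorlabdan-19-oate | O=C1CC[C@@H]2[C@](C)(CCC[C@]2(C)C(=O)OCC[Si](C)(C)C)[C@H]1CC=O
F4 | step 2 | 2-(trimethylsilyl)ethyl 12-hydroxy-8-oxo-13,14,15,16,17-pentanorlabdan-19-oate | O=C1CC[C@@H]2[C@](C)(CCC[C@]2(C)C(=O)OCC[Si](C)(C)C)[C@H]1CCO
F0 | step 8 | none | none
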